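**Assumption:** labdane numbering is used for positions (C3 carbinol; C8 carbinol carrying formyl C17; C9 carrying the side chain C11–C15; C10 angular methyl); the D-fructose-derived Shi ketone and the organometallic solutions are bought.

**Retrosynthetic overview**
1. Target ⇒ 17-nor C8 ketone: the formyl carbon C17 is added last as a 1,3-dithiane anion, equatorial attack setting C8.
2. Decalone ⇒ acyclic (R)-epoxy triene ending in a (Z)-silyl enol ether; one epoxide-initiated cation–olefin cascade closes ring A first (C4–C5), then ring B (C10–C9).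
3. Key disconnection C11–C12: the enol ether is the γ-alkylation product of a siloxyallyl anion (ketone homoenolate from acylsilane + vinyllithium + Brook shift) with a (Z)-γ-bromo enoate. This one step fixes the enol-ether regio- and stereochemistry and brings in the whole Z side chain.
4. Acylsilane ⇒ acetyltrimethylsilane enolate + (R)-6,7-epoxygeranyl bromide; the epoxide (Shi epoxidation of geranyl acetate) is the only source of absolute configuration.

**Route**

Step 1
Reactants: 1 geranyl acetate
Product: 2 (R)-6,7-epoxygeranyl acetate [(2E)-5-[(2R)-3,3-dimethyloxiran-2-yl]-3-methylpent-2-en-1-yl acetate]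
Conditions: Shi ketone (D-fructose-derived, 30 mol%), Oxone, K2CO3, Bu4NHSO4, MeCN–DMM–aq. borate buffer, 0 °C
Reagents that add atoms: Oxone (potassium peroxymonosulfate), [K+].[O-]S(=O)(=O)OO
Why: Shi asymmetric epoxidation: the chiral dioxirane epoxidises only the electron-rich distal trisubstituted alkene (the 2,3-alkene is deactivated by the allylic acetate) through the spiro transition state that gives the (R)-epoxide (about 90–95% ee; a later crystalline intermediate can be recrystallised if needed), the stereocentre that becomes C3 and later dictates C5, C9 and C10.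

Step 2
Reactants: 2 (R)-6,7-epoxygeranyl acetate
Product: 3 (R)-6,7-epoxygeraniol [(2E)-5-[(2R)-3,3-dimethyloxiran-2-yl]-3-methylpent-2-en-1-ol]
Conditions: K2CO3 (cat.), MeOH, 0 °C
Reagents that add atoms: none
Why: Base-catalysed transesterification (methanolysis) removes the acetate while the trisubstituted epoxide is inert to methoxide at 0 °C.

Step 3
Reactants: 3 (R)-6,7-epoxygeraniol
Product: 5 (R)-6,7-epoxygeranyl bromide [(2R)-3-[(3E)-5-bromo-3-methylpent-3-en-1-yl]-2,2-dimethyloxirane], via epoxygeranyl mesylate 4 (not isolated)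
Conditions: MsCl, Et3N, THF, −40 °C; then LiBr, THF, 0 °C
Reagents that add atoms: lithium bromide, [Li+].[Br-]
Why: Mesylation followed by SN2 displacement with bromide (Finkelstein-type) converts the primary allylic alcohol into the allylic bromide with retention of the E alkene under non-acidic conditions that spare the epoxide.

Step 4
Reactants: 5 (R)-6,7-epoxygeranyl bromide; 6 acetyltrimethylsilane
Product: 8 (4E)-7-[(2R)-3,3-dimethyloxiran-2-yl]-5-methyl-1-(trimethylsilyl)hept-4-en-1-one, via lithium enolate 7 (not isolated)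
Conditions: 6, LDA, THF, −78 °C; then 5, DMPU, −78 → −20 °C
Reagents that add atoms: none
Why: Enolate alkylation: the lithium enolate of the acylsilane (one enolisable site only) is C-alkylated by the primary allylic bromide in an SN2 reaction, joining C6 to C7 and placing the silyl-bearing carbonyl carbon at the future C8.

Step 5
Reactants: 9 methyl 3-methylbut-2-enoate
Product: 10 methyl (2Z)-4-bromo-3-methylbut-2-enoate
Conditions: NBS, AIBN (cat.), PhCF3, 85 °C; Z isomer separated from E by chromatography
Reagents that add atoms: N-bromosuccinimide, O=C1CCC(=O)N1Br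
Why: Wohl–Ziegler allylic bromination through the delocalised allyl radical gives both 4-bromo isomers, and the Z isomer (CH2Br cis to CO2Me), whose geometry becomes the 13Z alkene of the target, is isolated.

Step 6
Reactants: 8 (4E)-7-[(2R)-3,3-dimethyloxiran-2-yl]-5-methyl-1-(trimethylsilyl)hept-4-en-1-one; 11 vinyl bromide; 10 methyl (2Z)-4-bromo-3-methylbut-2-enoate
Product: 15 methyl (2Z,6Z,10E)-13-[(2R)-3,3-dimethyloxiran-2-yl]-3,11-dimethyl-7-[(trimethylsilyl)oxy]trideca-2,6,10-trienoate, via vinyllithium 12 (not isolated), via lithium silyl alkoxide 13 (not isolated), via siloxyallyllithium 14 (not isolated)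
Conditions: 11, t-BuLi (2 equiv), Et2O–THF, −78 °C; 8, −78 → −40 °C; then cannulated into 10 (1.5 equiv), THF, −78 °C; Et3N-buffered work-up
Reagents that add atoms: none
Why: Vinyllithium 1,2-addition to the acylsilane and [1,2]-Brook rearrangement generate a siloxyallyl anion, a ketone homoenolate in which C11 (the normally electrophilic β-carbon of the C8 carbonyl) is nucleophilic, and its SN2 γ-alkylation by the allylic bromide forms C11–C12 and gives the regiodefined Z silyl enol ether (cisoid O–Li-chelated anion) with the Z enoate geometry carried over unchanged.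

Step 7
Reactants: 15 methyl (2Z,6Z,10E)-13-[(2R)-3,3-dimethyloxiran-2-yl]-3,11-dimethyl-7-[(trimethylsilyl)oxy]trideca-2,6,10-trienoate
Product: 16 methyl (2Z)-5-[(1S,4aS,6R,8aR)-6-hydroxy-5,5,8a-trimethyl-2-oxodecahydronaphthalen-1-yl]-3-methylpent-2-enoate
Conditions: MeAlCl2 (2.2 equiv), CH2Cl2, −94 → −78 °C; then 1 M HCl–THF work-up
Reagents that add atoms: none
Why: Lewis-acid epoxide-initiated cation–olefin bicyclisation (Stork–Eschenmoser chair–chair folding with a silyl enol ether terminator): ring A closes first (C4–C5) and ring B second (C10–C9), the epoxide oxygen ending equatorial at C3 so that anti addition across the E alkene sets the trans ring fusion (C5, C10), the Z enol ether places the C9 side chain equatorial (also the thermodynamic α-keto epimer), and the oxocarbenium ion collapses to the C8 ketone.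

Step 8
Reactants: 16 methyl (2Z)-5-[(1S,4aS,6R,8aR)-6-hydroxy-5,5,8a-trimethyl-2-oxodecahydronaphthalen-1-yl]-3-methylpent-2-enoate; 17 1,3-dithiane
Product: 19 methyl (2Z)-5-[(1S,2R,4aS,6R,8aR)-2-(1,3-dithian-2-yl)-2,6-dihydroxy-5,5,8a-trimethyldecahydronaphthalen-1-yl]-3-methylpent-2-enoate, via 2-lithio-1,3-dithiane 18 (not isolated)
Conditions: 17 (3 equiv), n-BuLi, THF, −30 °C; anhydrous CeCl3, −78 °C; then 16, −78 → −40 °C; H2O
Reagents that add atoms: none
Why: Corey–Seebach addition of the 1,3-dithiane anion (formyl anion equivalent, used with CeCl3 to lower basicity so that the enoate and the enolisable ketone survive) to the C8 ketone, the bulky nucleophile entering from the equatorial direction, anti to the syn-axial C10 methyl, which gives the axial C8 hydroxyl and equatorial C17 required by the target.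

Step 9
Reactants: 19 methyl (2Z)-5-[(1S,2R,4aS,6R,8aR)-2-(1,3-dithian-2-yl)-2,6-dihydroxy-5,5,8a-trimethyldecahydronaphthalen-1-yl]-3-methylpent-2-enoate
Product: 20 methyl (2Z)-5-[(1S,2R,4aS,6R,8aR)-2-formyl-2,6-dihydroxy-5,5,8a-trimethyldecahydronaphthalen-1-yl]-3-methylpent-2-enoate (target)
Conditions: PhI(O2CCF3)2, NaHCO3, MeCN–H2O (9:1), 0 °C
Reagents that add atoms: water, O
Why: Oxidative dithioacetal hydrolysis with hypervalent iodine (Stork–Zhao conditions) unmasks the formyl group in minutes at 0 °C; C8 is quaternary and cannot epimerise, and the enoate and both hydroxyls are untouched.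

**Compound list**
1 | geranyl acetate | CC(=O)OC/C=C(\C)CCC=C(C)C | starting material
2 | (R)-6,7-epoxygeranyl acetate | CC(=O)OC/C=C(\C)CC[C@H]1OC1(C)C | intermediate
3 | (R)-6,7-epoxygeraniol | OC/C=C(\C)CC[C@H]1OC1(C)C | intermediate
4 | (R)-6,7-epoxygeranyl mesylate | CS(=O)(=O)OC/C=C(\C)CC[C@H]1OC1(C)C | intermediate
5 | (R)-6,7-epoxygeranyl bromide | BrC/C=C(\C)CC[C@H]1OC1(C)C | intermediate
6 | acetyltrimethylsilane | CC(=O)[Si](C)(C)C | starting material
7 | lithium 1-(trimethylsilyl)ethen-1-olate | [Li]OC(=C)[Si](C)(C)C | intermediate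
8 | (4E)-7-[(2R)-3,3-dimethyloxiran-2-yl]-5-methyl-1-(trimethylsilyl)hept-4-en-1-one | C[Si](C)(C)C(=O)CC/C=C(\C)CC[C@H]1OC1(C)C | intermediate
9 | methyl 3-methylbut-2-enoate | COC(=O)C=C(C)C | starting material
10 | methyl (2Z)-4-bromo-3-methylbut-2-enoate | COC(=O)/C=C(/C)CBr | intermediate
11 | vinyl bromide | BrC=C | starting material
12 | vinyllithium | [Li]C=C | intermediate
13 | lithium (6E)-9-[(2R)-3,3-dimethyloxiran-2-yl]-7-methyl-3-(trimethylsilyl)nona-1,6-dien-3-olate (C3 not controlled) | [Li]OC(C=C)([Si](C)(C)C)CC/C=C(\C)CC[C@H]1OC1(C)C | intermediate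
14 | [(2Z,6E)-9-[(2R)-3,3-dimethyloxiran-2-yl]-7-methyl-3-[(trimethylsilyl)oxy]nona-2,6-dien-1-yl]lithium | [Li]C/C=C(\O[Si](C)(C)C)CC/C=C(\C)CC[C@H]1OC1(C)C | intermediate
15 | methyl (2Z,6Z,10E)-13-[(2R)-3,3-dimethyloxiran-2-yl]-3,11-dimethyl-7-[(trimethylsilyl)oxy]trideca-2,6,10-trienoate | COC(=O)/C=C(/C)CC/C=C(\O[Si](C)(C)C)CC/C=C(\C)CC[C@H]1OC1(C)C | intermediate
16 | methyl (2Z)-5-[(1S,4aS,6R,8aR)-6-hydroxy-5,5,8a-trimethyl-2-oxodecahydronaphthalen-1-yl]-3-methylpent-2-enoate | COC(=O)/C=C(/C)CC[C@H]1[C@]2(C)CC[C@@H](O)C(C)(C)[C@H]2CCC1=O | intermediate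
17 | 1,3-dithiane | C1CSCSC1 | starting material
18 | 2-lithio-1,3-dithiane | [Li]C1SCCCS1 | intermediate
19 | methyl (2Z)-5-[(1S,2R,4aS,6R,8aR)-2-(1,3-dithian-2-yl)-2,6-dihydroxy-5,5,8a-trimethyldecahydronaphthalen-1-yl]-3-methylpent-2-enoate | COC(=O)/C=C(/C)CC[C@H]1[C@]2(C)CC[C@@H](O)C(C)(C)[C@H]2CC[C@]1(O)C3SCCCS3 | intermediate
20 | methyl (2Z)-5-[(1S,2R,4aS,6R,8aR)-2-formyl-2,6-dihydroxy-5,5,8a-trimethyldecahydronaphthalen-1-yl]-3-methylpent-2-enoate | COC(=O)/C=C(/C)CC[C@H]1[C@]2(C)CC[C@@H](O)C(C)(C)[C@H]2CC[C@]1(O)C=O | target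

**Step count**
Total: 9 steps. Longest linear sequence: 8 (steps 1, 2, 3, 4, 6, 7, 8, 9); step 5 is a one-step side branch.

**Steps most likely to fail, with fallbacks**

Step 6. The siloxyallyllithium may attack the ester of 10, add in conjugate fashion with ring closure to a cyclopropane, or alkylate at the α-carbon. The fallback keeps the homoenolate but removes the ester from the anion step. It sets out from 8: the anion 14 is generated as before and alkylated with ICH2Bpin to give 2-[(3Z,7E)-10-[(2R)-3,3-dimethyloxiran-2-yl]-8-methyl-4-[(trimethylsilyl)oxy]deca-3,7-dien-1-yl]-4,4,5,5-tetramethyl-1,3,2-dioxaborolane F1. MeAlCl2 cyclisation of this enol ether, as in step 7, gives the bicyclic hydroxy keto boronate F2. C12–C13 is then made by sp3–sp2 Suzuki–Miyaura coupling (Pd(OAc)2, RuPhos, K3PO4, toluene–H2O, 80 °C) with methyl (2Z)-3-iodobut-2-enoate F3, itself obtained from methyl but-2-ynoate with NaI in AcOH (anti hydroiodination). The coupling retains the Z geometry and comes back to the route at 16.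

Step 7. The labile TMS enol ether may be protodesilylated before it can terminate the cascade, or the cation may stop after ring A. The fallback changes from the cationic to the radical manifold and sets out from 15. Cp2TiCl (from Cp2TiCl2 and Mn, THF, rt, no protic additive) opens the epoxide homolytically; the C4 radical closes ring A and the C10 radical adds to C9 of the enol ether. The resulting α-siloxy C8 radical is trapped by a second Cp2TiCl and loses a β-hydrogen to give the bicyclic trimethylsilyl enol ether F4 (Δ7 isomer shown, with its Δ8(9) isomer). Dilute HCl work-up hydrolyses it and the route is rejoined at 16.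

Step 8. The dithiane anion may enolise the hindered C8 ketone or deprotonate or attack the enoate. The fallback replaces the sulfur-based formyl equivalent by an alkene that is cleaved afterwards; it sets out from 16. 2-Methylprop-1-enylmagnesium bromide with CeCl3 (THF, −78 → 0 °C) adds from the equatorial face to give the tertiary allylic alcohol F5 (C8 hydroxyl axial, 2-methylprop-1-enyl equatorial). Ozonolysis (O3, CH2Cl2–MeOH, −78 °C, Sudan III end point, then Me2S) cleaves only the electron-rich trisubstituted alkene, leaves the electron-poor enoate, and arrives directly at 20.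

**Further compounds**
F1 | step 6 | 2-[(3Z,7E)-10-[(2R)-3,3-dimethyloxiran-2-yl]-8-methyl-4-[(trimethylsilyl)oxy]deca-3,7-dien-1-yl]-4,4,5,5-tetramethyl-1,3,2-dioxaborolane | CC1(C)OB(OC1(C)C)CC/C=C(\O[Si](C)(C)C)CC/C=C(\C)CC[C@H]2OC2(C)C
F2 | step 6 | (1S,4aS,6R,8aR)-6-hydroxy-5,5,8a-trimethyl-1-[2-(4,4,5,5-tetramethyl-1,3,2-dioxaborolan-2-yl)ethyl]octahydronaphthalen-2(1H)-one | CC1(C)OB(OC1(C)C)CC[C@H]2[C@]3(C)CC[C@@H](O)C(C)(C)[C@H]3CCC2=O
F3 | step 6 | methyl (2Z)-3-iodobut-2-enoate | COC(=O)/C=C(/C)I
F4 | step 7 | methyl (2Z)-5-[(1S,4aS,6R,8aR)-6-hydroxy-5,5,8a-trimethyl-2-[(trimethylsilyl)oxy]-1,4,4a,5,6,7,8,8a-octahydronaphthalen-1-yl]-3-methylpent-2-enoate | COC(=O)/C=C(/C)CC[C@H]1[C@]2(C)CC[C@@H](O)C(C)(C)[C@H]2CC=C1O[Si](C)(C)C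
F5 | step 8 | methyl (2Z)-5-[(1S,2S,4aS,6R,8aR)-2,6-dihydroxy-5,5,8a-trimethyl-2-(2-methylprop-1-en-1-yl)decahydronaphthalen-1-yl]-3-methylpent-2-enoate | COC(=O)/C=C(/C)CC[C@H]1[C@]2(C)CC[C@@H](O)C(C)(C)[C@H]2CC[C@]1(O)C=C(C)C
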